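Slowness is what the cold runs show first: after 40.0 min the south-east run holds 22.7% of open intermediate and the north run 23.2%, although c(substrate) is 0.34 M against 0.50 M and c(partner) is 0.525 M against 0.79 M.

| flask | substrate | partner | temperature | remark | time |
|---|---|---|---|---|---|
| south-east | 0.34 M | 0.525 M | −14 °C | run made earlier |  |
| west | 0.75 M | 0.525 M | 11 °C | run made earlier |  |
| north | 0.50 M | 0.79 M | −14 °C | run made earlier |  |
| summer | 0.50 M | 0.525 M | 5 °C |  | 20 min |
| dawn | 0.50 M | 0.525 M | −10 °C |  | 20 min |
| noon | 0.50 M | 0.525 M | −25 °C |  | 20 min |
| autumn | 0.50 M | 0.525 M | 20 °C |  | 20 min |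

| run | time / min | open intermediate / % | target / % |
|---|---|---|---|
| south-east | 10.0 | 6.5 | 0 |
| south-east | 20.0 | 11.7 | 0.1 |
| south-east | 30.0 | 21.6 | 0 |
| south-east | 40.0 | 22.7 | 0 |
| west | 1.33 | 15.5 | 0 |
| west | 3.00 | 25.4 | 1.5 |
| west | 6.00 | 29.4 | 0 |
| west | 15.0 | 13.8 | 1.1 |
| north | 10.0 | 9.7 | 0.7 |
| north | 20.0 | 12.1 | 0.9 |
| north | 30.0 | 16.6 | 0 |
| north | 40.0 | 23.2 | 0 |

(readings scatter by 1 percentage point)

- on the list of suspects stand: partner -> second intermediate; substrate <-> open intermediate; substrate <-> dormant form; open intermediate + second intermediate -> target; 2 second intermediate -> homo product; open intermediate -> side product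

- the flask with the highest amount of open intermediate, in percent of the substrate charged ("all alike" if they lie within 1.5 percentage points) (summer / dawn / noon / autumn / all alike)
- final open intermediate, as a percentage of the substrate charged, in summer
- final open intermediate, as a percentage of the substrate charged, in dawn
- final open intermediate, as a percentage of the substrate charged, in noon
- final open intermediate, as a percentage of the substrate charged, in autumn

The percentage in those two cold runs hardly notices the charges, so I read the making of open intermediate as first order, with a cold rate at −14 °C of 0.00574 min⁻¹. The west run at 11 °C holds 15.5% after 1.33 min, a rate of 0.117 min⁻¹. Its reading is highest at 6.00 min, 29.4%, and falls to 13.8% at 15.0 min. Call the west rate over the cold rate the speed-up factor, 20.3.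

Anna argues from making alone: the amount is rate times time. Spreading the factor evenly per degree, she gets 3.05% for noon and 18.6% for dawn, and a rate of 0.345 min⁻¹ for autumn, so the warmest flask should win.

Ben argues that open intermediate rises and falls, and he assumes that the peak time shifts by the same factor. His scale is the clock ratio r, a dimensionless time: the time over the peak time at that temperature. Its zero point is r equal to one, the flask stopped exactly at its peak. Autumn gets 9.86, far past the peak, summer 1.62, dawn 0.266. Reading summer on the west run's fall, I reckon 23.0%, more than Anna's dawn, so I side with Ben.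

The forecast, on Ben's side, names summer, with 24% for summer against my 23.0%, 17% for dawn, 2.4% for noon and 1% for autumn, and adds: “A reversible tail could leave a little in autumn.”

The flasks give summer as the highest, with 26.4% in summer, 20.8% in dawn, 3.07% in noon and 0.887% in autumn.

    partner → second intermediate (k = 0.0120 min⁻¹, Ea = 90.0 kJ mol⁻¹)
    substrate ⇌ open intermediate (K = 2.90, k = 0.0880 min⁻¹, Ea = 77.0 kJ mol⁻¹, ΔH = −42.0 kJ mol⁻¹)
    substrate ⇌ dormant form (K = 0.480, k = 0.0100 min⁻¹, Ea = 92.0 kJ mol⁻¹, ΔH = −30.0 kJ mol⁻¹)
    open intermediate + second intermediate → target (k = 0.0730 L mol⁻¹ min⁻¹, Ea = 48.0 kJ mol⁻¹)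
    2 second intermediate → homo product (k = 0.0810 L mol⁻¹ min⁻¹, Ea = 56.0 kJ mol⁻¹)
    open intermediate → side product (k = 0.0760 min⁻¹, Ea = 92.0 kJ mol⁻¹)
    (constants at 5 °C)

Anna's rule has its region below r equal to one, where dawn stands at 0.266: noon holds 3.07% and dawn 20.8%. A neighbouring flask at −5 °C, with autumn's charges and time, gets a peak time of 41.2 min from the same factor, so its clock ratio is 0.485, below one, which on this reckoning puts it in her region. Her rate times time gives 33.9% for it, and the flask at −5 °C holds 31.1% of open intermediate, more than summer's 26.4%. The flask at −5 °C holds 58.9% as substrate and 6.36% as side product.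

(The numbers in the tables stem from a simulated flask on assumed constants; the scatter is artificial.)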